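**Retrosynthetic overview**

1. The strategy rests on ring A, a hexasubstituted phloroglucinol. Its carbons are numbered 1 to 6: carbon 1 bears the butyryl group, carbon 3 the geranyl group and carbon 5 the CH2 bridge to ring B, and these alternate with the oxygenated carbons 2, 4 and 6. A 3-silyloxycyclobutenone joined to a silyloxyalkyne gives exactly this pattern.
2. Ring A is cut into ring B cyclobutenone 18 and silyloxyalkyne 24, which carries the butyryl group as a ketal. The bonds between ring A carbons 1 and 6 and between carbons 2 and 3 are new, and the bond between carbons 5 and 6 is re-formed.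
3. Cyclobutenone 18 comes from a [2+2] cycloaddition of the aldoketene of ring B propanoic acid 9 with geranyl silyloxyalkyne 15. Acid 9 comes from ring B monomer 5 and allyl acrylate. Monomer 5 comes from acetylated 2-methylphloroglucinol by palladium-catalysed asymmetric dearomative geranylation, which sets the only stereocentre (R).
4. Ring order: ring B first, then the four-membered ring, then ring A. The end game is acid hydrolysis of the ketal and the two methyl enol ethers, then desilylation.

Key step: step 13

Assumptions: the ligand enantiomer in step 3 is the one that gives the (R)-centre; 8 is drawn with both methoxy groups on the ring carbons that flank the quaternary centre, and any regioisomeric methyl enol ether converges on the same triketone in step 14; the butyryl group is masked as a dioxolane, not a dimethyl ketal, to keep the sixth ring substituent small.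

**Route**

Step 1
Reactants: 1 2-methylphloroglucinol
Product: 2 1-(2,4,6-trihydroxy-3-methylphenyl)ethan-1-one
Conditions: AcCl (1.05 equiv), AlCl3 (3.5 equiv), PhNO2/CH2Cl2, 0 °C to rt; aq. HCl work-up
Reagents that add atoms: acetyl chloride, CC(=O)Cl
Why: Friedel–Crafts C-acylation of a phloroglucinol, in which the two free ring positions of 1 are equivalent by symmetry and the first acyl group deactivates the ring towards a second one.

Step 2
Reactants: 3 geraniol
Product: 4 geranyl methyl carbonate
Conditions: ClCO2Me (1.2 equiv), pyridine, CH2Cl2, 0 °C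
Reagents that add atoms: methyl chloroformate, COC(=O)Cl
Why: O-acylation of a primary allylic alcohol with a chloroformate, which leaves the (E)-olefin untouched.

Step 3
Reactants: 2 1-(2,4,6-trihydroxy-3-methylphenyl)ethan-1-one; 4 geranyl methyl carbonate
Product: 5 (4R)-2-acetyl-4-[(2E)-3,7-dimethylocta-2,6-dien-1-yl]-3,5-dihydroxy-4-methylcyclohexa-2,5-dien-1-one (ring B monomer)
Conditions: Pd2(dba)3·CHCl3 (2.5 mol %), N,N'-(trans-cyclohexane-1,2-diyl)bis[2-(diphenylphosphanyl)benzamide] (7.5 mol %, the enantiomer that delivers (4R)-5), degassed THF, 0 °C to rt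
Reagents that add atoms: none
Why: Tsuji–Trost asymmetric allylic alkylation run as a dearomatization, in which zerovalent palladium ionizes 4 to the π-geranyl complex and methoxide, the phloroglucinolate attacks through its electron-rich methyl-bearing carbon at the unhindered CH2 terminus of the allyl unit (linear E product), and the chiral ligand pocket selects the face of that prochiral ring carbon and so sets the quaternary centre as R.

Step 4
Reactants: 5 ring B monomer; 6 allyl acrylate
Product: 7 allyl 3-[(3R)-5-acetyl-3-geranyl-2,4-dihydroxy-3-methyl-6-oxocyclohexa-1,4-dien-1-yl]propanoate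
Conditions: 6 (1.3 equiv), Et3N (0.3 equiv), MeCN, 50 °C
Reagents that add atoms: none
Why: Michael addition of a cyclic β-tricarbonyl C–H acid to an acrylate, in which the only unsubstituted nucleophilic carbon of ring B reacts and the quaternary centre is not involved.

Step 5
Reactants: 7 Michael adduct
Product: 8 allyl 3-[(3R)-5-acetyl-3-geranyl-2,4-dimethoxy-3-methyl-6-oxocyclohexa-1,4-dien-1-yl]propanoate
Conditions: Me3SiCHN2 (3 equiv), toluene/MeOH 4:1, 0 °C to rt
Reagents that add atoms: (trimethylsilyl)diazomethane, C[Si](C)(C)C=[N+]=[N-]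
Why: O-methylation of the two acidic enols by diazomethane chemistry, which alkylates on oxygen only and leaves the ester, the ketones and the olefins alone.

Step 6
Reactants: 8 bis(methyl enol ether) allyl ester
Product: 9 3-[(3R)-5-acetyl-3-geranyl-2,4-dimethoxy-3-methyl-6-oxocyclohexa-1,4-dien-1-yl]propanoic acid
Conditions: Pd(PPh3)4 (5 mol %), HCO2H (2 equiv), Et3N (2.5 equiv), THF, rt; cold pH 5 buffer work-up; used at once
Reagents that add atoms: none
Why: Tsuji–Trost deallylation of an allyl ester with formate as the hydride donor, under near-neutral conditions that tolerate the enol ethers, the dienone and the geranyl chain.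

Step 7
Reactants: 10 geranyl bromide; 11 ethynylmagnesium bromide
Product: 12 (4E)-5,9-dimethyldeca-4,8-dien-1-yne
Conditions: 11 (1.5 equiv), CuCl (10 mol %), THF, 0 to 50 °C
Reagents that add atoms: none
Why: copper-catalysed coupling of an alkynyl Grignard reagent with a primary allylic bromide, which proceeds by direct substitution at the CH2 terminus and keeps the (E)-geometry.

Step 8
Reactants: 12 (4E)-5,9-dimethyldeca-4,8-dien-1-yne
Product: 15 geranyl silyloxyalkyne, via lithium acetylide 13 (not isolated), via lithium ynolate 14 (not isolated)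
Conditions: n-BuLi (1.05 equiv), THF, −78 °C; LiOOt-Bu (from t-BuOOH and LiN(SiMe3)2), −78 to 0 °C; i-Pr3SiOTf (1.3 equiv), −78 to 0 °C; chromatography on Et3N-deactivated silica
Reagents that add atoms: tert-butyl hydroperoxide, CC(C)(C)OO; triisopropylsilyl trifluoromethanesulfonate, CC(C)[Si](OS(=O)(=O)C(F)(F)F)(C(C)C)C(C)C
Why: oxidation of a lithium acetylide to the lithium ynolate by oxygen transfer from lithium tert-butyl peroxide, followed by O-silylation, which a bulky silyl triflate directs to oxygen.

Step 9
Reactants: 9 ring B propanoic acid; 15 geranyl silyloxyalkyne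
Product: 18 ring B cyclobutenone (both epimers at the ring CH), via acid chloride 16 (not isolated), via ketene 17 (not isolated)
Conditions: Me2C=C(Cl)NMe2 (1.1 equiv), CH2Cl2, 0 °C, 30 min; then 15 (1.5 equiv), Et3N (2 equiv, slow addition), toluene, 0 °C to rt; rapid filtration through Et3N-deactivated silica
Reagents that add atoms: none
Why: neutral conversion of the acid into its chloride with an α-chloroenamine, dehydrochlorination to the aldoketene and in situ [2+2] ketene–silyloxyalkyne cycloaddition, in which the nucleophilic geranyl-bearing alkyne carbon bonds to the ketene carbonyl carbon so that the silyloxy group ends on carbon 3 of the cyclobutenone, while the new CH centre is uncontrolled and later becomes an arene carbon.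

Step 10
Reactants: 19 hex-1-yn-3-ol
Product: 20 hex-1-yn-3-one
Conditions: IBX (1.5 equiv), EtOAc, 75 °C; filtration, careful concentration
Reagents that add atoms: none
Why: hypervalent-iodine oxidation of a secondary propargylic alcohol to the ynone without touching the terminal alkyne.

Step 11
Reactants: 20 hex-1-yn-3-one
Product: 21 2-ethynyl-2-propyl-1,3-dioxolane
Conditions: Me3SiOCH2CH2OSiMe3 (1.3 equiv), Me3SiOTf (5 mol %), CH2Cl2, −78 to −20 °C; pyridine quench
Reagents that add atoms: 1,2-bis(trimethylsilyloxy)ethane, C[Si](C)(C)OCCO[Si](C)(C)C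
Why: aprotic silyl-triflate-catalysed ketalization (Noyori conditions) at low temperature, which converts the carbonyl group of a conjugated ynone without conjugate addition of an alcohol.

Step 12
Reactants: 21 2-ethynyl-2-propyl-1,3-dioxolane
Product: 24 ketal silyloxyalkyne, via lithium acetylide 22 (not isolated), via lithium ynolate 23 (not isolated)
Conditions: n-BuLi (1.05 equiv), THF, −78 °C; LiOOt-Bu (from t-BuOOH and LiN(SiMe3)2), −78 to 0 °C; i-Pr3SiOTf (1.3 equiv), −78 °C; chromatography on Et3N-deactivated silica
Reagents that add atoms: tert-butyl hydroperoxide, CC(C)(C)OO; triisopropylsilyl trifluoromethanesulfonate, CC(C)[Si](OS(=O)(=O)C(F)(F)F)(C(C)C)C(C)C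
Why: the same acetylide-to-ynolate oxidation and O-silylation as in step 8, with the propargylic dioxolane inert to the bases and the silyl triflate consumed by the ynolate at −78 °C.

Step 13
Reactants: 18 ring B cyclobutenone; 24 ketal silyloxyalkyne
Product: 29 ring A phenol, via vinylketene 25 (not isolated), via vinylcyclobutenone 26 (not isolated), via dienylketene 27 (not isolated), via cyclohexadienone 28 (not isolated)
Conditions: 24 (2.5 equiv), toluene (0.2 M), 80 °C then 110 °C, sealed tube, argon
Reagents that add atoms: none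
Why: Thermal 4π electrocyclic opening of 18 gives silyloxy vinylketene 25, whose ketene C=C adds 24 in a [2+2] cycloaddition, the nucleophilic ketal-bearing alkyne carbon bonding to the ketene carbonyl carbon (new bond between ring A carbons 1 and 6) and the oxygen-bearing alkyne carbon to the geranyl-bearing ketene carbon (new bond between ring A carbons 2 and 3), to give vinylcyclobutenone 26. A second 4π opening gives dienylketene 27, and a thermal disrotatory 6π electrocyclization re-forms the bond between ring A carbons 5 and 6 and closes ring A as cyclohexadienone 28, which tautomerizes to phenol 29. The closest known reaction type is the Danheiser benzannulation of cyclobutenones with silyloxyalkynes. No stereocentre is created, because the epimeric CH of 18 and the sp3 carbons of 26 and 28 all end as arene carbons, and the quaternary centre of ring B is a remote spectator under neutral heating. The step needs the regiochemistry of the [2+2] addition, which the polarization of the silyloxyalkyne secures so that the ketal carbon lies between two oxygens, and it needs capture of 25 by 24 ahead of ketene dimerization, which the excess of 24 secures, while the reversible opening of 26 lets only the dienylketene with the vinyl group turned inward go on. The tied-back dioxolane keeps the sixth substituent small enough for the hexasubstituted ring to close.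

Step 14
Reactants: 29 ring A phenol
Product: 30 bis(triisopropylsilyl) ether of the target (oxygens on ring A carbons 2 and 4 silylated)
Conditions: 1 M aq. HCl/THF 1:4, rt to 40 °C
Reagents that add atoms: water, O
Why: acid hydrolysis of the dioxolane through an oxocarbenium ion stabilized by the electron-rich ring, and addition–elimination of water at the two vinylogous methyl esters, give the butyryl ketone and the triketone, while the aryl silyl ethers survive dilute acid and keep the oxygens on ring A carbons 2 and 4 from closing chroman or pyran rings onto the geranyl chain or ring B.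

Step 15
Reactants: 30 bis(triisopropylsilyl) ether of the target
Product: 31 target CNP0209203.1
Conditions: Bu4NF (2.5 equiv), AcOH (2.5 equiv), THF, 0 °C to rt, argon; pH 4 work-up
Reagents that add atoms: none
Why: fluoride cleaves the two hindered aryl silyl ethers through pentacoordinate silicon, while the acetic acid buffer keeps the oxidation-prone phloroglucinol and the triketone protonated, and no olefin or stereocentre is touched.

**Compound list**

1 | 2-methylphloroglucinol (2-methylbenzene-1,3,5-triol) | Cc1c(O)cc(O)cc1O | starting material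
2 | 1-(2,4,6-trihydroxy-3-methylphenyl)ethan-1-one | CC(=O)c1c(O)cc(O)c(C)c1O | intermediate
3 | geraniol | OC/C=C(\C)CCC=C(C)C | starting material
4 | geranyl methyl carbonate | COC(=O)OC/C=C(\C)CCC=C(C)C | intermediate
5 | (4R)-2-acetyl-4-[(2E)-3,7-dimethylocta-2,6-dien-1-yl]-3,5-dihydroxy-4-methylcyclohexa-2,5-dien-1-one (ring B monomer) | O=C1C=C(O)[C@@](C)(C/C=C(\C)CCC=C(C)C)C(O)=C1C(C)=O | intermediate
6 | allyl acrylate | C=CC(=O)OCC=C | starting material
7 | allyl 3-[(3R)-5-acetyl-3-geranyl-2,4-dihydroxy-3-methyl-6-oxocyclohexa-1,4-dien-1-yl]propanoate | C=CCOC(=O)CCC1=C(O)[C@@](C)(C/C=C(\C)CCC=C(C)C)C(O)=C(C(C)=O)C1=O | intermediate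
8 | allyl 3-[(3R)-5-acetyl-3-geranyl-2,4-dimethoxy-3-methyl-6-oxocyclohexa-1,4-dien-1-yl]propanoate | C=CCOC(=O)CCC1=C(OC)[C@@](C)(C/C=C(\C)CCC=C(C)C)C(OC)=C(C(C)=O)C1=O | intermediate
9 | 3-[(3R)-5-acetyl-3-geranyl-2,4-dimethoxy-3-methyl-6-oxocyclohexa-1,4-dien-1-yl]propanoic acid | OC(=O)CCC1=C(OC)[C@@](C)(C/C=C(\C)CCC=C(C)C)C(OC)=C(C(C)=O)C1=O | intermediate
10 | geranyl bromide | BrC/C=C(\C)CCC=C(C)C | starting material
11 | ethynylmagnesium bromide | C#C[Mg]Br | starting material
12 | (4E)-5,9-dimethyldeca-4,8-dien-1-yne | C#CC/C=C(\C)CCC=C(C)C | intermediate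
13 | lithium acetylide of 12 | [Li]C#CC/C=C(\C)CCC=C(C)C | intermediate
14 | lithium (4E)-5,9-dimethyldeca-4,8-dien-1-yn-1-olate (ynolate) | [Li]OC#CC/C=C(\C)CCC=C(C)C | intermediate
15 | triisopropyl{[(4E)-5,9-dimethyldeca-4,8-dien-1-yn-1-yl]oxy}silane (geranyl silyloxyalkyne) | CC(C)[Si](OC#CC/C=C(\C)CCC=C(C)C)(C(C)C)C(C)C | intermediate
16 | acid chloride of 9 | ClC(=O)CCC1=C(OC)[C@@](C)(C/C=C(\C)CCC=C(C)C)C(OC)=C(C(C)=O)C1=O | intermediate
17 | aldoketene of 9 (ring B–CH2–CH=C=O) | O=C=CCC1=C(OC)[C@@](C)(C/C=C(\C)CCC=C(C)C)C(OC)=C(C(C)=O)C1=O | intermediate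
18 | 4-{[(3R)-5-acetyl-3-geranyl-2,4-dimethoxy-3-methyl-6-oxocyclohexa-1,4-dien-1-yl]methyl}-2-geranyl-3-(triisopropylsilyloxy)cyclobut-2-en-1-one, both epimers at carbon 4 of the four-membered ring | O=C1C(C/C=C(\C)CCC=C(C)C)=C(O[Si](C(C)C)(C(C)C)C(C)C)C1CC2=C(OC)[C@@](C)(C/C=C(\C)CCC=C(C)C)C(OC)=C(C(C)=O)C2=O | intermediate
19 | hex-1-yn-3-ol (racemic) | CCCC(O)C#C | starting material
20 | hex-1-yn-3-one | CCCC(=O)C#C | intermediate
21 | 2-ethynyl-2-propyl-1,3-dioxolane | CCCC1(C#C)OCCO1 | intermediate
22 | lithium acetylide of 21 | CCCC1(C#C[Li])OCCO1 | intermediate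
23 | lithium 2-(2-propyl-1,3-dioxolan-2-yl)ethyn-1-olate (ynolate) | CCCC1(C#CO[Li])OCCO1 | intermediate
24 | triisopropyl{[(2-propyl-1,3-dioxolan-2-yl)ethynyl]oxy}silane (ketal silyloxyalkyne) | CCCC1(C#CO[Si](C(C)C)(C(C)C)C(C)C)OCCO1 | intermediate
25 | silyloxy vinylketene from ring opening of 18 (CH2–ring B trans to the ketene carbon) | O=C=C(C/C=C(\C)CCC=C(C)C)/C(O[Si](C(C)C)(C(C)C)C(C)C)=C/CC1=C(OC)[C@@](C)(C/C=C(\C)CCC=C(C)C)C(OC)=C(C(C)=O)C1=O | intermediate
26 | 4-vinylcyclobutenone from 25 and 24 (both epimers at the ring sp3 carbon) | O=C1C(C2(CCC)OCCO2)=C(O[Si](C(C)C)(C(C)C)C(C)C)C1(C/C=C(\C)CCC=C(C)C)/C(O[Si](C(C)C)(C(C)C)C(C)C)=C/CC3=C(OC)[C@@](C)(C/C=C(\C)CCC=C(C)C)C(OC)=C(C(C)=O)C3=O | intermediate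
27 | dienylketene from ring opening of 26 (vinyl group turned inward) | O=C=C(C1(CCC)OCCO1)/C(O[Si](C(C)C)(C(C)C)C(C)C)=C(C/C=C(\C)CCC=C(C)C)\C(O[Si](C(C)C)(C(C)C)C(C)C)=C\CC2=C(OC)[C@@](C)(C/C=C(\C)CCC=C(C)C)C(OC)=C(C(C)=O)C2=O | intermediate
28 | cyclohexa-2,4-dienone from 6π closure of 27 (both epimers at the ring CH) | O=C1C(C2(CCC)OCCO2)=C(O[Si](C(C)C)(C(C)C)C(C)C)C(C/C=C(\C)CCC=C(C)C)=C(O[Si](C(C)C)(C(C)C)C(C)C)C1CC3=C(OC)[C@@](C)(C/C=C(\C)CCC=C(C)C)C(OC)=C(C(C)=O)C3=O | intermediate
29 | ring A phenol: carbon 1 2-propyl-1,3-dioxolan-2-yl, carbons 2 and 4 triisopropylsilyloxy, carbon 3 geranyl, carbon 5 CH2–ring B ((R)-bis(methyl enol ether)), carbon 6 OH | CCCC1(OCCO1)c2c(O)c(CC3=C(OC)[C@@](C)(C/C=C(\C)CCC=C(C)C)C(OC)=C(C(C)=O)C3=O)c(O[Si](C(C)C)(C(C)C)C(C)C)c(C/C=C(\C)CCC=C(C)C)c2O[Si](C(C)C)(C(C)C)C(C)C | intermediate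
30 | target with the oxygens on ring A carbons 2 and 4 as triisopropylsilyl ethers (ring B free triketone, R) | CCCC(=O)c1c(O)c(CC2=C(O)[C@@](C)(C/C=C(\C)CCC=C(C)C)C(O)=C(C(C)=O)C2=O)c(O[Si](C(C)C)(C(C)C)C(C)C)c(C/C=C(\C)CCC=C(C)C)c1O[Si](C(C)C)(C(C)C)C(C)C | intermediate
31 | (4R)-2-acetyl-6-[(3-butanoyl-5-geranyl-2,4,6-trihydroxyphenyl)methyl]-4-geranyl-3,5-dihydroxy-4-methylcyclohexa-2,5-dien-1-one (CNP0209203.1) | CCCC(=O)c1c(O)c(C/C=C(\C)CCC=C(C)C)c(O)c(CC2=C(O)[C@@](C)(C/C=C(\C)CCC=C(C)C)C(O)=C(C(C)=O)C2=O)c1O | target

**Step count**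

Total step count: 15. Longest linear sequence: 9 steps (steps 1, 3, 4, 5, 6, 9, 13, 14, 15).

**Steps most likely to fail**

Step 13. The hindered, inductively deactivated alkyne 24 may capture vinylketene 25 too slowly. Ketene dimerization, loss or migration of the silyl group of 18, or acylation of the new phenol by ketene intermediates would then take over, or the crowded 6π closure may stall. The fallback sets out from 5 and comes back at 31. Commercial 1-(2,4,6-trihydroxyphenyl)butan-1-one is C-geranylated with geranyl bromide 10 (aq. KOH, 0 °C) to 1-(3-geranyl-2,4,6-trihydroxyphenyl)butan-1-one F1. Monomer 5 is converted with formaldehyde and dimethylamine (EtOH, rt) into its Mannich base F2 at the free ring carbon. Warming F2 with F1 (dioxane, 80 °C) eliminates dimethylamine to the ring B methylene trione F3, which the single free arene carbon of F1 captures by conjugate addition to give 31 directly.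

Step 9. The neighbouring ring B carbonyl oxygen may attack the acyl chloride or the ketene through a six-membered acyloxy oxocarbenium ion and then lose a methyl group to an enol lactone. The aldoketene may also dimerize, and the silyl enol ether of 18 may hydrolyse on isolation. The fallback sets out from 5 and comes back at 18 through ketene 17. C-Alkylation of 5 at its free ring carbon with 1-bromo-3-diazopropan-2-one (K2CO3, acetone, 0 °C) gives the diazoketone F4, and O-methylation (Me3SiCHN2, toluene/MeOH) gives its bis(methyl enol ether) F5. Photochemical Wolff rearrangement of F5 in the presence of 15 generates 17 without an acyl chloride, chloride ion or base, and the [2+2] cycloaddition gives 18. Irradiation is stopped as soon as the diazoketone is consumed.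

Step 3. Alkylation may occur at the unsubstituted ring carbon or at oxygen in place of the methyl-bearing carbon. The product may be geranylated further, the π-geranyl complex may partly scramble its E/Z geometry, or the facial selectivity may be insufficient. The fallback sets out from 2 and comes back at 5. Base-mediated dearomative C-geranylation of 2 with geranyl bromide 10 (NaOMe, MeOH, 0 °C) gives the racemic monomer F6. Its enantiomers are separated by preparative chromatography on a chiral stationary phase, and the (R)-enantiomer 5 continues.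

**Further compounds**

F1 | step 13 | 1-(3-geranyl-2,4,6-trihydroxyphenyl)butan-1-one | CCCC(=O)c1c(O)cc(O)c(C/C=C(\C)CCC=C(C)C)c1O
F2 | step 13 | Mannich base of 5, (4R)-2-acetyl-6-[(dimethylamino)methyl]-4-geranyl-3,5-dihydroxy-4-methylcyclohexa-2,5-dien-1-one | CN(C)CC1=C(O)[C@@](C)(C/C=C(\C)CCC=C(C)C)C(O)=C(C(C)=O)C1=O
F3 | step 13 | ring B methylene trione, (4S)-6-acetyl-4-geranyl-5-hydroxy-4-methyl-2-methylidenecyclohex-5-ene-1,3-dione (same spatial arrangement at the quaternary carbon as in 5; only the descriptor changes with the priorities) | C=C1C(=O)[C@@](C)(C/C=C(\C)CCC=C(C)C)C(O)=C(C(C)=O)C1=O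
F4 | step 9 | diazoketone, (4R)-2-acetyl-6-(3-diazo-2-oxopropyl)-4-geranyl-3,5-dihydroxy-4-methylcyclohexa-2,5-dien-1-one | [N-]=[N+]=CC(=O)CC1=C(O)[C@@](C)(C/C=C(\C)CCC=C(C)C)C(O)=C(C(C)=O)C1=O
F5 | step 9 | bis(methyl enol ether) of the diazoketone | [N-]=[N+]=CC(=O)CC1=C(OC)[C@@](C)(C/C=C(\C)CCC=C(C)C)C(OC)=C(C(C)=O)C1=O
F6 | step 3 | racemic ring B monomer | O=C1C=C(O)C(C)(C/C=C(\C)CCC=C(C)C)C(O)=C1C(C)=O
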